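**Strategy.** In the oxane ring (O, C15, C1, C2, C3, C4; cembrane locants) the ether oxygen lies between two fully substituted carbons, C15 (CMe2) and C4, each bonded to a ring CH. This is the bridgehead pattern of an 8-oxabicyclo[3.2.1]octene, so the route rests on an amine-catalysed asymmetric (4+3) cycloaddition of 2,5-dimethylfuran with a 4-siloxypentadienal: the furan α-carbons become C15 and C4, and the bonds C1–C15 and C3–C4 form in one operation, setting C1 and C4. The furan β-carbons are later cut apart into the second C15 methyl and C5. Acetoxylation at C3, removal of the C2 carbonyl, a Negishi coupling and a Ni/Cr ring closure complete the 14-membered ring.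

Key step: step 3

Remark on locants: cembrane locants are used for all intermediates. C1 is the oxane CH that carries C14, C2 the oxane CH2, C3 the acetoxy carbon, C4 the C(CH3)–O carbon, C5 to C14 the other macrocycle carbons, C15 the CMe2 carbon, and C16 the bridge carbon that ends as a C15 methyl group.

The antipode of the imidazolidinone that leads to the drawn configuration is assigned by a test reaction.

Step 1
Reactants: 1 2-methylfuran
Product: 3 (E)-4-oxopent-2-enal, via (Z)-4-oxopent-2-enal 2 (not isolated)
Conditions: NBS, NaHCO3, acetone/H2O (10:1), −15 °C; then pyridine (cat.), rt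
Reagents that add atoms: water (O)
Why: Bromination of the furan and attack of water open the ring (oxidative furan ring opening of the Achmatowicz type) to the cis enedicarbonyl compound 2, which pyridine isomerises to the more stable E isomer.

Step 2
Reactants: 3 (E)-4-oxopent-2-enal
Product: 4 (E)-4-(trimethylsilyloxy)penta-2,4-dienal
Conditions: Me3SiOTf, Et3N, Et2O, 0 °C
Reagents that add atoms: trimethylsilyl triflate (C[Si](C)(C)OS(=O)(=O)C(F)(F)F)
Why: Soft enolisation of the methyl ketone (silyl enol ether formation) gives the 2-siloxydiene, the aldehyde having no enolisable hydrogen and the E enal geometry staying untouched.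

Step 3
Reactants: 4 (E)-4-(trimethylsilyloxy)penta-2,4-dienal; 5 2,5-dimethylfuran
Product: 7 (1R,2S,5R)-2-(2-hydroxyethyl)-1,5-dimethyl-8-oxabicyclo[3.2.1]oct-6-en-3-one, via keto aldehyde 6 (not isolated)
Conditions: 5 (3 equiv), cis-5-benzyl-2-tert-butyl-3-methylimidazolidin-4-one trifluoroacetate (20 mol %, antipode chosen for the C1 configuration of 6), CH2Cl2, −78 °C; then NaBH4, MeOH, −78 °C
Reagents that add atoms: none
Why: Condensation of the aldehyde of 4 with the imidazolidinone should give an iminium ion whose siloxypentadienyl unit is an amino-substituted 2-siloxyallyl cation (C1–C2–C3), which adds across the two α-carbons of the furan diene to form C1–C15 and C3–C4, and hydrolysis of the enamine and of the silyl oxocarbenium ion then gives keto aldehyde 6. The closest known reaction type is the amine-catalysed asymmetric (4+3) cycloaddition of 4-siloxypentadienals with 2,5-disubstituted furans. A single (4+3) closure builds the seven-membered carbocycle C1–C2–C3–C4–C5–C16–C15 and with it the oxane ring, whose oxygen is the furan oxygen. C1 is set by the benzyl and tert-butyl groups of the catalyst, which leave one face of the E iminium ion open, and C4 and C15 follow from the compact (endo) transition state that places the side chain equatorial, cis to the etheno bridge. The step needs ring closure to outrun proton loss from the first-formed furanium ion, which the two α-methyl groups secure because neither attacked carbon carries a hydrogen, and any axial C1 epimer would converge on the equatorial one through the enol. The NaBH4 quench reduces only the aldehyde, the ketone being flanked by a quaternary and a tertiary carbon.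

Step 4
Reactants: 7 hydroxy ketone
Product: 8 (1R,2S,5R)-1,5-dimethyl-2-[2-(triethylsilyloxy)ethyl]-8-oxabicyclo[3.2.1]oct-6-en-3-one
Conditions: Et3SiCl, imidazole, CH2Cl2, 0 °C
Reagents that add atoms: chlorotriethylsilane (CC[Si](Cl)(CC)CC)
Why: Silyl ether formation masks the primary alcohol against the base of step 5 and stops it from closing a hemiketal on the ketone.

Step 5
Reactants: 8 silyl ether
Product: 11 C3-acetoxy ketone, via potassium enolate 9 (not isolated), via potassium alkoxide 10 (not isolated)
Conditions: KN(SiMe3)2, THF, −78 °C; 2-(phenylsulfonyl)-3-phenyloxaziridine, −78 °C; then Ac2O, −78 to 0 °C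
Reagents that add atoms: 2-(phenylsulfonyl)-3-phenyloxaziridine (O=S(=O)(N1OC1c1ccccc1)c1ccccc1); acetic anhydride (CC(=O)OC(C)=O)
Why: Kinetic deprotonation should take a proton of the less substituted C3 methylene, and the enolate is oxidised (Davis enolate hydroxylation) on the exo face away from the etheno bridge, the axial attack usual for bicyclo[3.2.1]octan-3-one enolates, so that the C3 oxygen ends trans to the bridge carbon C5 and is acetylated in the flask as its potassium alkoxide.

Step 6
Reactants: 11 C3-acetoxy ketone
Product: 12 C2-endo alcohol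
Conditions: LiBH(s-Bu)3, THF, −78 °C; then H2O
Reagents that add atoms: none
Why: Hydride should add to the C2 carbonyl from the exo face (ketone reduction with a bulky borohydride) to give the endo alcohol trans-diaxial to the acetate, an arrangement from which the acetyl group cannot migrate, and this temporary centre disappears in step 8.

Step 7
Reactants: 12 C2-endo alcohol
Product: 13 imidazolylthiocarbonyl ester of 12
Conditions: 1,1'-thiocarbonyldiimidazole, DMAP (cat.), toluene, 90 °C
Reagents that add atoms: 1,1'-thiocarbonyldiimidazole (S=C(n1ccnc1)n1ccnc1)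
Why: Thioacylation of the secondary alcohol under neutral conditions gives the substrate for radical deoxygenation without disturbing the acetate or the silyl ether.

Step 8
Reactants: 13 imidazolylthiocarbonyl ester
Product: 14 C2-deoxygenated bicycle
Conditions: Bu3SnH, AIBN (cat.), toluene, 100 °C
Reagents that add atoms: none
Why: Barton–McCombie deoxygenation: the stannyl radical adds to the thiocarbonyl group, the C2–O bond fragments and the secondary radical is reduced by Bu3SnH faster than a 1,2-acyloxy shift can occur, so that C1, C3, C4 and C15 stay untouched.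

Step 9
Reactants: 14 C2-deoxygenated bicycle
Product: 17 lactol aldehyde, via ozonide 15 (not isolated), via silyl dialdehyde 16 (not isolated)
Conditions: O3, CH2Cl2, −78 °C; PPh3, −78 °C to rt; then HF·pyridine, THF, 0 °C
Reagents that add atoms: ozone ([O-][O+]=O)
Why: Ozonolysis of the only alkene cuts the C5–C16 bridge into two formyl groups on quaternary carbons, and desilylation lets the C13 hydroxyl, held cis to C16 by the C1 configuration, close a six-membered lactol on C16 alone, which tells the two formyl carbons apart.

Step 10
Reactants: 17 lactol aldehyde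
Product: 18 E-enamide lactol
Conditions: (EtO)2P(O)CH2C(O)NMe2, LiCl, i-Pr2NEt, MeCN, rt
Reagents that add atoms: diethyl [2-(dimethylamino)-2-oxoethyl]phosphonate (CCOP(=O)(CC(=O)N(C)C)OCC)
Why: Horner–Wadsworth–Emmons olefination with LiCl and a mild amine base should take the free C5 aldehyde and not the lactol-masked C16, giving the E enamide that brings in C6 and C7.

Step 11
Reactants: 18 E-enamide lactol
Product: 19 dithiolane alcohol
Conditions: HSCH2CH2SH, BF3·OEt2, CH2Cl2, −40 to 0 °C
Reagents that add atoms: ethane-1,2-dithiol (SCCS)
Why: Lewis acid thioacetalisation opens the lactol to the C16 dithiolane and sets the C13 hydroxyl free, while acetate, amide and the ring ether are inert at low temperature and any thiol that adds to the enamide is removed in step 12.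

Step 12
Reactants: 19 dithiolane alcohol
Product: 20 3-[(2S,3R,5R)-3-acetoxy-5-(2-hydroxyethyl)-2,6,6-trimethyloxan-2-yl]-N,N-dimethylpropanamide
Conditions: Raney Ni, H2 (1 atm), EtOH, 50 °C
Reagents that add atoms: none
Why: Raney nickel desulfurisation (Mozingo reduction) turns C16 into the second methyl group on C15 and, under hydrogen, saturates the C5=C6 bond in the same flask, after which C15 is no longer a stereocentre.

Step 13
Reactants: 20 hydroxy amide
Product: 21 primary iodide of 20
Conditions: I2, PPh3, imidazole, CH2Cl2, 0 °C to rt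
Reagents that add atoms: iodine (I-I)
Why: Appel iodination of the only hydroxyl group gives the primary C13 iodide needed for zinc insertion.

Step 14
Reactants: 22 3-bromobut-3-en-1-ol
Product: 23 2-bromo-4-iodobut-1-ene
Conditions: I2, PPh3, imidazole, CH2Cl2, 0 °C
Reagents that add atoms: iodine (I-I)
Why: Appel iodination converts the primary alcohol into the iodide and leaves the bromoalkene alone.

Step 15
Reactants: 23 2-bromo-4-iodobut-1-ene
Product: 24 2-bromohept-1-en-5-yne
Conditions: 1-propynyllithium, THF/DMPU, −78 to 0 °C
Reagents that add atoms: 1-propynyllithium ([Li]C#CC)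
Why: SN2 alkylation of the lithium acetylide by the primary iodide builds the C10–C11 bond, the bromoalkene being inert to the acetylide.

Step 16
Reactants: 24 2-bromohept-1-en-5-yne
Product: 26 (E)-2-bromo-6-iodohepta-1,5-diene, via alkenylzirconocene chloride 25 (not isolated)
Conditions: Cp2Zr(H)Cl (2 equiv), THF, rt to 40 °C; then I2, 0 °C
Reagents that add atoms: iodine (I-I)
Why: Hydrozirconation is a syn addition that, under equilibration by excess reagent, should place zirconium on the less hindered methyl-bearing alkyne carbon, and iodinolysis with retention then gives the E iodoalkene, the 1,1-disubstituted bromoalkene reacting far more slowly than the alkyne.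

Step 17
Reactants: 21 primary iodide; 26 (E)-2-bromo-6-iodohepta-1,5-diene
Product: 28 N,N-dimethyl-3-{(2S,3R,5R)-3-acetoxy-5-[(3E)-7-bromo-3-methylocta-3,7-dien-1-yl]-2,6,6-trimethyloxan-2-yl}propanamide, via alkylzinc iodide 27 (not isolated)
Conditions: Zn dust, LiCl, THF, 40 °C; then 26, Pd(PPh3)4 (5 mol %), THF, rt
Reagents that add atoms: none
Why: Negishi coupling of the primary alkylzinc iodide with the iodoalkene forms C12–C13 with retention of the E geometry, oxidative addition into C–I being much faster than into the C–Br bond that is kept for ring closure.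

Step 18
Reactants: 28 bromo diene amide
Product: 29 3-{(2S,3R,5R)-3-acetoxy-5-[(3E)-7-bromo-3-methylocta-3,7-dien-1-yl]-2,6,6-trimethyloxan-2-yl}propanal
Conditions: Cp2Zr(H)Cl (1.5 equiv), THF, rt; then H2O
Reagents that add atoms: none
Why: Hydrozirconation of the tertiary amide (amide to aldehyde reduction) gives a zirconium hemiaminal that releases the C7 aldehyde only on work-up and should leave the acetate, the bromoalkene and the trisubstituted alkene alone.

Step 19
Reactants: 29 bromo diene aldehyde
Product: 30 macrocyclic allylic alcohols (both C7 epimers)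
Conditions: CrCl2 (10 equiv), NiCl2 (10 mol %), DMSO, 50 °C, 0.002 M
Reagents that add atoms: none
Why: Nozaki–Hiyama–Kishi reaction: nickel inserts into the C–Br bond and the alkenylchromium species formed by transmetallation adds only to the aldehyde, closing the 14-membered ring at C7–C8 and creating the exo-methylene carbinol without control at C7, which the next two steps correct.

Step 20
Reactants: 30 macrocyclic allylic alcohols
Product: 31 macrocyclic enone
Conditions: Dess–Martin periodinane, CH2Cl2, 0 °C
Reagents that add atoms: none
Why: Dess–Martin oxidation converts both C7 epimers into one α-methylene ketone under neutral conditions that spare the acetate and the alkenes.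

Step 21
Reactants: 31 macrocyclic enone
Product: 32 CNP0202897.1
Conditions: (S)-2-methyl-CBS-oxazaborolidine (20 mol %), catecholborane, toluene, −78 °C
Reagents that add atoms: none
Why: Corey–Bakshi–Shibata reduction: the 2-substituted alkenyl group (C8) acts as the large and the C6 methylene as the small substituent, so the (S)-catalyst should deliver hydride 1,2 to the face that gives the 7R carbinol, without touching the acetate.

**Compound list**

1 | 2-methylfuran | Cc1ccco1 | starting material
2 | (Z)-4-oxopent-2-enal | CC(=O)/C=C\C=O | intermediate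
3 | (E)-4-oxopent-2-enal | CC(=O)/C=C/C=O | intermediate
4 | (E)-4-(trimethylsilyloxy)penta-2,4-dienal | C=C(O[Si](C)(C)C)/C=C/C=O | intermediate
5 | 2,5-dimethylfuran | Cc1ccc(C)o1 | starting material
6 | keto aldehyde, 2-[(1R,2S,5R)-1,5-dimethyl-3-oxo-8-oxabicyclo[3.2.1]oct-6-en-2-yl]acetaldehyde (side chain equatorial, cis to the etheno bridge) | O=CC[C@@H]1C(=O)C[C@]2(C)C=C[C@@]1(C)O2 | intermediate
7 | hydroxy ketone, (1R,2S,5R)-2-(2-hydroxyethyl)-1,5-dimethyl-8-oxabicyclo[3.2.1]oct-6-en-3-one | OCC[C@@H]1C(=O)C[C@]2(C)C=C[C@@]1(C)O2 | intermediate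
8 | silyl ether, (1R,2S,5R)-1,5-dimethyl-2-[2-(triethylsilyloxy)ethyl]-8-oxabicyclo[3.2.1]oct-6-en-3-one | CC[Si](CC)(CC)OCC[C@@H]1C(=O)C[C@]2(C)C=C[C@@]1(C)O2 | intermediate
9 | potassium enolate of 8 (enolate double bond C2=C3) | CC[Si](CC)(CC)OCC[C@@H]1C([O-])=C[C@]2(C)C=C[C@@]1(C)O2.[K+] | intermediate
10 | potassium alkoxide of the C3-hydroxy ketone (oxygen at C3 exo, axial) | CC[Si](CC)(CC)OCC[C@@H]1C(=O)[C@@H]([O-])[C@]2(C)C=C[C@@]1(C)O2.[K+] | intermediate
11 | C3-acetoxy ketone: 8 with an acetoxy group at C3, exo and axial, anti to the etheno bridge and trans to the C1 side chain | CC[Si](CC)(CC)OCC[C@@H]1C(=O)[C@@H](OC(C)=O)[C@]2(C)C=C[C@@]1(C)O2 | intermediate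
12 | C2-endo alcohol: 11 with the carbonyl reduced, hydroxyl syn to the etheno bridge and trans to the acetate | CC[Si](CC)(CC)OCC[C@@H]1[C@H](O)[C@@H](OC(C)=O)[C@]2(C)C=C[C@@]1(C)O2 | intermediate
13 | imidazolylthiocarbonyl ester of 12 | CC[Si](CC)(CC)OCC[C@@H]1[C@H](OC(=S)n3ccnc3)[C@@H](OC(C)=O)[C@]2(C)C=C[C@@]1(C)O2 | intermediate
14 | C2-deoxygenated bicycle: C2 is CH2, C3 acetoxy exo, C1 side chain CH2CH2OSiEt3 equatorial, methyl groups on the bridgeheads C4 and C15, bridge C5=C16 | CC[Si](CC)(CC)OCC[C@@H]1C[C@@H](OC(C)=O)[C@]2(C)C=C[C@@]1(C)O2 | intermediate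
15 | ozonide of 14 (1,2,4-trioxolane on C5 and C16) | CC[Si](CC)(CC)OCC[C@@H]1C[C@@H](OC(C)=O)[C@]2(C)C3OOC(O3)[C@@]1(C)O2 | intermediate
16 | silyl dialdehyde: oxane with formyl groups on C4 (C5) and C15 (C16), both cis to the C1 side chain, C3 acetoxy trans to C5 | CC[Si](CC)(CC)OCC[C@@H]2C[C@@H](OC(C)=O)[C@](C)(C=O)O[C@]2(C)C=O | intermediate
17 | lactol aldehyde: C13 oxygen bonded to C16 (six-membered lactol cis-fused at C1–C15, both C16 epimers), C5 formyl group free | OC1OCC[C@@H]2C[C@@H](OC(C)=O)[C@](C)(C=O)O[C@]12C | intermediate
18 | E-enamide lactol: C5 formyl group of 17 replaced by (E)-CH=CH–C(O)NMe2 | OC1OCC[C@@H]2C[C@@H](OC(C)=O)[C@](C)(/C=C/C(=O)N(C)C)O[C@]12C | intermediate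
19 | dithiolane alcohol: C16 as 1,3-dithiolan-2-yl, C13 hydroxyl free | OCC[C@@H]2C[C@@H](OC(C)=O)[C@](C)(/C=C/C(=O)N(C)C)O[C@]2(C)C1SCCS1 | intermediate
20 | hydroxy amide, 3-[(2S,3R,5R)-3-acetoxy-5-(2-hydroxyethyl)-2,6,6-trimethyloxan-2-yl]-N,N-dimethylpropanamide | OCC[C@@H]2C[C@@H](OC(C)=O)[C@](C)(CCC(=O)N(C)C)OC2(C)C | intermediate
21 | primary iodide: 20 with the hydroxyl group replaced by iodine, same configuration | ICC[C@@H]2C[C@@H](OC(C)=O)[C@](C)(CCC(=O)N(C)C)OC2(C)C | intermediate
22 | 3-bromobut-3-en-1-ol | C=C(Br)CCO | starting material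
23 | 2-bromo-4-iodobut-1-ene | C=C(Br)CCI | intermediate
24 | 2-bromohept-1-en-5-yne | C=C(Br)CCC#CC | intermediate
25 | alkenylzirconocene chloride, (E)-Cp2Zr(Cl)–C(CH3)=CH–CH2CH2–C(Br)=CH2 | C=C(Br)CC/C=C(\C)[Zr](Cl)(C1C=CC=C1)C1C=CC=C1 | intermediate
26 | (E)-2-bromo-6-iodohepta-1,5-diene | C=C(Br)CC/C=C(\C)I | intermediate
27 | alkylzinc iodide from 21 | I[Zn]CC[C@@H]2C[C@@H](OC(C)=O)[C@](C)(CCC(=O)N(C)C)OC2(C)C | intermediate
28 | bromo diene amide, N,N-dimethyl-3-{(2S,3R,5R)-3-acetoxy-5-[(3E)-7-bromo-3-methylocta-3,7-dien-1-yl]-2,6,6-trimethyloxan-2-yl}propanamide | C=C(Br)CC/C=C(\C)CC[C@@H]2C[C@@H](OC(C)=O)[C@](C)(CCC(=O)N(C)C)OC2(C)C | intermediate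
29 | bromo diene aldehyde, 3-{(2S,3R,5R)-3-acetoxy-5-[(3E)-7-bromo-3-methylocta-3,7-dien-1-yl]-2,6,6-trimethyloxan-2-yl}propanal | C=C(Br)CC/C=C(\C)CC[C@@H]2C[C@@H](OC(C)=O)[C@](C)(CCC=O)OC2(C)C | intermediate
30 | macrocyclic allylic alcohols: skeleton and configuration of the target at C1, C3 and C4, both C7 epimers | C=C1CC/C=C(\C)CC[C@@H]2C[C@@H](OC(C)=O)[C@](C)(CCC1O)OC2(C)C | intermediate
31 | macrocyclic enone: C7 ketone next to the C8 exo-methylene group | C=C1CC/C=C(\C)CC[C@@H]2C[C@@H](OC(C)=O)[C@](C)(CCC1=O)OC2(C)C | intermediate
32 | CNP0202897.1, (1R,3R,4S,7R,11E)-3-acetoxy-4,15-epoxycembra-8(19),11-dien-7-ol | C=C1CC/C=C(\C)CC[C@@H]2C[C@@H](OC(C)=O)[C@](C)(CC[C@H]1O)OC2(C)C | target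

**Step count.** 21 steps in total; the longest linear sequence is 18 steps (steps 1 to 13 and 17 to 21).

**Steps most likely to fail, with fallbacks**

Step 3. The iminium-bound cation may be captured by the furan at one carbon only and then lose a proton or be hydrolysed (open-chain alkylation instead of ring closure), or face shielding by the catalyst may be too weak, so that C1 and with it C4 form with low enantioselectivity. The fallback sets out from 5 and keeps the two-bond (4+3) closure but separates it from the asymmetric event. Compound 5 is combined with the oxyallyl cation generated from 1,1,3-trichloroacetone (NaOCH2CF3, CF3CH2OH) to give racemic 2,2-dichloro-1,5-dimethyl-8-oxabicyclo[3.2.1]oct-6-en-3-one F1. Zn–Cu couple in NH4Cl/MeOH removes both chlorines to give meso 1,5-dimethyl-8-oxabicyclo[3.2.1]oct-6-en-3-one F2. Enantiotopos-selective deprotonation with a lithium bis(1-phenylethyl)amide (antipode chosen for the series shown, LiCl, THF, −100 °C) and alkylation of the enolate with 2-(triethylsilyloxy)ethyl triflate should give the axial C1 epimer of 8 F3. Equilibration with DBU through the enol moves the side chain into the equatorial position, and the sequence comes back to the route at 8.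

Step 10. The lactol may open under the amine base, so that the phosphonate anion also attacks C16 and site selectivity between the two formyl carbons is lost. The fallback sets out from 17. Methanol with pyridinium p-toluenesulfonate should turn the lactol into the cyclic methyl acetal aldehyde F4; the hindered C5 aldehyde should not form an acyclic acetal without a dehydrating agent. The same olefination then gives the enamide methyl acetal F5. The conditions of step 11 convert the methyl acetal into the dithiolane, so the sequence comes back at 19.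

Step 19. Insertion of nickel into the C–Br bond of the bromoalkene may be so slow that reduction or pinacol coupling of the aldehyde and intermolecular addition win over ring closure. The fallback sets out from 28 and changes the electrophile before the aldehyde is set free. Copper-catalysed halogen exchange (CuI, NaI, trans-N,N'-dimethylcyclohexane-1,2-diamine, dioxane, 110 °C) should give the iodoalkene amide F6. Cp2Zr(H)Cl then gives the iodoalkene aldehyde F7. The Ni/Cr ring closure (CrCl2, NiCl2, DMSO), now possible at room temperature, leads back to 30.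

**Further compounds**

F1 | step 3 | 2,2-dichloro-1,5-dimethyl-8-oxabicyclo[3.2.1]oct-6-en-3-one (racemic) | CC12C=CC(C)(O1)C(Cl)(Cl)C(=O)C2
F2 | step 3 | 1,5-dimethyl-8-oxabicyclo[3.2.1]oct-6-en-3-one (meso) | CC12C=CC(C)(O1)CC(=O)C2
F3 | step 3 | axial C1 epimer of 8 | CC[Si](CC)(CC)OCC[C@H]1C(=O)C[C@]2(C)C=C[C@@]1(C)O2
F4 | step 10 | cyclic methyl acetal aldehyde (17 with OCH3 in place of the lactol OH) | COC1OCC[C@@H]2C[C@@H](OC(C)=O)[C@](C)(C=O)O[C@]12C
F5 | step 10 | enamide methyl acetal (18 with OCH3 in place of the lactol OH) | COC1OCC[C@@H]2C[C@@H](OC(C)=O)[C@](C)(/C=C/C(=O)N(C)C)O[C@]12C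
F6 | step 19 | iodoalkene amide (28 with iodine in place of bromine) | C=C(I)CC/C=C(\C)CC[C@@H]2C[C@@H](OC(C)=O)[C@](C)(CCC(=O)N(C)C)OC2(C)C
F7 | step 19 | iodoalkene aldehyde (29 with iodine in place of bromine) | C=C(I)CC/C=C(\C)CC[C@@H]2C[C@@H](OC(C)=O)[C@](C)(CCC=O)OC2(C)C
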